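**Plan**
1. Retrosynthetic cuts, in order: the nine O-benzyl groups; the C4–C4a bond of the upper (epicatechin-type) unit, which opens its ring C to an epoxy aryl ether; the C6'–C8 biaryl bond; the O1–C2 ether bond of the upper unit; the epoxide/vinyl unit back to an aryl aldehyde.
2. Forward: the three-carbon chain and the O1–C2 ether are built on a 2-bromo-4,5-bis(benzyloxy)phenyl unit (future upper ring B). Its bromide is then joined to C8 of perbenzylated (+)-catechin, which supplies the lower rings A, B and C ready-made. The upper ring C is closed last, and hydrogenolysis ends the route.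
3. Enabling feature: the upper ring A is a phloroglucinol ring. In its 3,5-bis(benzyloxy)phenyl ether the two C–H positions ortho to O1 (either becomes C4a) are equivalent and activated by all three ring oxygens. With O1–C2 in place, one of them lies within six-ring reach of the terminal epoxide carbon C4, so ring A needs no halogen or metal.
4. Stereochemistry: lower C2 (R) and C3 (S) come from (+)-catechin. Upper C3 (R) comes from a tartrate-controlled Sharpless kinetic-resolution epoxidation. Upper C2 (R) comes from Mitsunobu inversion (erythro to threo, hence 2,3-cis). The ring closure breaks neither C–O bond.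

Key step: step 9

Assumption: the C6'–C8 biaryl axis has three ortho substituents, but the target is specified without axial configuration; it is treated as configurationally undefined, so 13, 14 and 15 may appear as interconverting rotamers.

**Route**

Step 1
Reactants: 1 3,4-bis(benzyloxy)benzaldehyde
Product: 2 4,5-bis(benzyloxy)-2-bromobenzaldehyde
Conditions: Br2, NaOAc, AcOH, rt
Reagents that add atoms: bromine, BrBr
Why: Electrophilic aromatic bromination is directed para to the 3-benzyloxy group (the oxygen not conjugated with the formyl group), giving the 6-bromo isomer as in the bromination of veratraldehyde.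

Step 2
Reactants: 2 4,5-bis(benzyloxy)-2-bromobenzaldehyde
Product: 3 rac-1-[4,5-bis(benzyloxy)-2-bromophenyl]prop-2-en-1-ol
Conditions: CH2=CHMgBr, THF, −78 → 0 °C
Reagents that add atoms: vinylmagnesium bromide, C=C[Mg]Br
Why: Grignard 1,2-addition to the aldehyde is much faster than bromine–magnesium exchange at low temperature and gives the racemic carbinol that is resolved in the next step.

Step 3
Reactants: 3 rac-1-[4,5-bis(benzyloxy)-2-bromophenyl]prop-2-en-1-ol
Product: 4 (S)-[4,5-bis(benzyloxy)-2-bromophenyl][(2R)-oxiran-2-yl]methanol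
Conditions: Ti(OiPr)4 (0.2 equiv), diisopropyl L-(+)-tartrate (0.24 equiv), t-BuOOH (0.6 equiv), 4 Å MS, CH2Cl2, −20 °C
Reagents that add atoms: tert-butyl hydroperoxide, CC(C)(C)OO
Why: In this Sharpless kinetic-resolution epoxidation the L-(+)-tartrate catalyst epoxidizes (R)-3 much faster than (S)-3 and delivers oxygen to the alkene face that gives the erythro epoxy alcohol, so the (R)-oxirane centre is set by the reagent and the carbinol centre (now (S) only because oxiranyl outranks aryl) is selected by the resolution, while unreacted (S)-3 is removed by chromatography.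

Step 4
Reactants: 4 (S)-[4,5-bis(benzyloxy)-2-bromophenyl][(2R)-oxiran-2-yl]methanol; 5 3,5-bis(benzyloxy)phenol
Product: 6 (2R)-2-{(R)-[4,5-bis(benzyloxy)-2-bromophenyl][3,5-bis(benzyloxy)phenoxy]methyl}oxirane
Conditions: PPh3, DIAD, THF, 0 °C → rt
Reagents that add atoms: none
Why: In this Mitsunobu etherification the phenol displaces the alkoxyphosphonium group in an SN2 step with inversion, converting the erythro (S)-carbinol into the threo (R)-aryl ether needed for a 2,3-cis flavan, and the neutral conditions leave the neighbouring epoxide untouched.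

Step 5
Reactants: 7 (+)-catechin
Product: 8 (2R,3S)-5,7-bis(benzyloxy)-2-[3,4-bis(benzyloxy)phenyl]chroman-3-ol
Conditions: BnBr, K2CO3, DMF, 0 °C → rt
Reagents that add atoms: benzyl bromide, BrCc1ccccc1
Why: Williamson etherification with carbonate alkylates only the four acidic phenols and leaves the secondary 3-hydroxyl and both stereocentres untouched.

Step 6
Reactants: 8 (2R,3S)-5,7-bis(benzyloxy)-2-[3,4-bis(benzyloxy)phenyl]chroman-3-ol
Product: 9 (2R,3S)-3,5,7-tris(benzyloxy)-2-[3,4-bis(benzyloxy)phenyl]chromane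
Conditions: NaH, BnBr, n-Bu4NI (cat.), DMF, 0 °C → rt
Reagents that add atoms: benzyl bromide, BrCc1ccccc1
Why: Williamson O-benzylation of the secondary alkoxide masks the only remaining acidic hydrogen before the organolithium step, and with all phenols capped no base-mediated epimerization at C2 is open.

Step 7
Reactants: 9 (2R,3S)-3,5,7-tris(benzyloxy)-2-[3,4-bis(benzyloxy)phenyl]chromane
Product: 10 (2R,3S)-3,5,7-tris(benzyloxy)-2-[3,4-bis(benzyloxy)phenyl]-8-bromochromane
Conditions: NBS (1.0 equiv), CH2Cl2, −78 °C → rt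
Reagents that add atoms: N-bromosuccinimide, O=C1CCC(=O)N1Br
Why: Electrophilic bromination of the phloroglucinol-type ring A of benzylated flavan-3-ols takes place at C8, the more nucleophilic and less flanked of the two free positions (C6 lies between two benzyloxy groups), and one equivalent stops at the monobromide.

Step 8
Reactants: 10 (2R,3S)-3,5,7-tris(benzyloxy)-2-[3,4-bis(benzyloxy)phenyl]-8-bromochromane; 6 (2R)-2-{(R)-[4,5-bis(benzyloxy)-2-bromophenyl][3,5-bis(benzyloxy)phenoxy]methyl}oxirane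
Product: 13 (2R)-2-{(R)-[3,5-bis(benzyloxy)phenoxy][4,5-bis(benzyloxy)-2-((2R,3S)-3,5,7-tris(benzyloxy)-2-(3,4-bis(benzyloxy)phenyl)chroman-8-yl)phenyl]methyl}oxirane, via aryllithium 11 (not isolated), via lithium aryltriisopropoxyborate 12 (not isolated)
Conditions: 10, n-BuLi, THF, −78 °C; B(OiPr)3, −78 °C → rt; then 6, Pd(OAc)2 (3 mol %), SPhos, aq K3PO4, THF, 40–60 °C
Reagents that add atoms: none
Why: Bromine–lithium exchange, borylation and Suzuki–Miyaura coupling are run in one pot, in which the triisopropoxyborate resists the protodeboronation typical of 2,6-dialkoxyarylboron species, the bulky electron-rich dialkylbiarylphosphine lets zerovalent palladium insert into the hindered bromide and form the tri-ortho-substituted biaryl, and the mild aqueous phosphate leaves the terminal epoxide intact.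

Step 9
Reactants: 13 (2R)-2-{(R)-[3,5-bis(benzyloxy)phenoxy][4,5-bis(benzyloxy)-2-((2R,3S)-3,5,7-tris(benzyloxy)-2-(3,4-bis(benzyloxy)phenyl)chroman-8-yl)phenyl]methyl}oxirane
Product: 14 (2R,3R)-5,7-bis(benzyloxy)-2-{4,5-bis(benzyloxy)-2-[(2R,3S)-3,5,7-tris(benzyloxy)-2-(3,4-bis(benzyloxy)phenyl)chroman-8-yl]phenyl}chroman-3-ol
Conditions: AuCl3 (5 mol %), AgOTf (15 mol %), ClCH2CH2Cl (0.01 M), 0 °C → rt
Reagents that add atoms: none
Why: Cationic trivalent gold formed from AuCl3 and AgOTf binds the epoxide oxygen, and the carbon of the 3,5-bis(benzyloxy)phenoxy ring ortho to the ether oxygen (future C4a, activated ortho/para by all three ring oxygens) attacks the terminal epoxide carbon (future C4) from the backside in an SN2-like Friedel–Crafts alkylation, followed by rearomatization of the Wheland intermediate and proton transfer to the alkoxide. The closest known reaction type is the gold- or Lewis-acid-catalysed intramolecular epoxide–arene cyclization of aryl glycidyl ethers to chroman-3-ols, including 2-aryl cases. Ring C of the upper unit closes in a 6-endo-tet mode at the primary epoxide carbon, whereas 5-exo attack at the secondary carbon (leading to a dihydrobenzofuran) is disfavoured because that carbon is more hindered and is deactivated by the adjacent aryloxy-bearing carbon. No stereocentre is created: C4 is a CH2 group, the C3–O bond is never broken so C3 keeps the (R) configuration from step 3, and C2 keeps the (R) configuration from step 4, which makes the new ring 2,3-cis. The step needs site selectivity on ring A, secured because the two ortho positions are equivalent by the local symmetry of the phloroglucinol ether and the para position cannot reach; it also needs chemoselectivity over the other electron-rich rings and over ionization of the benzylic C2–O bond, secured by the kinetic advantage of six-ring closure at high dilution and by a mild catalyst at low temperature.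

Step 10
Reactants: 14 (2R,3R)-5,7-bis(benzyloxy)-2-{4,5-bis(benzyloxy)-2-[(2R,3S)-3,5,7-tris(benzyloxy)-2-(3,4-bis(benzyloxy)phenyl)chroman-8-yl]phenyl}chroman-3-ol
Product: 15 (2R,3R)-2-{2-[(2R,3S)-2-(3,4-dihydroxyphenyl)-3,5,7-trihydroxychroman-8-yl]-4,5-dihydroxyphenyl}chromane-3,5,7-triol
Conditions: H2 (1 atm), Pd(OH)2/C, THF/MeOH, rt
Reagents that add atoms: none
Why: Catalytic hydrogenolysis removes all nine benzyl ethers under conditions that are standard for benzylated flavan-3-ol oligomers and should leave the cyclic benzylic C2–O1 bonds, the biaryl bond and all four stereocentres untouched.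

**Compound list**
1 | 3,4-bis(benzyloxy)benzaldehyde | O=Cc1ccc(OCc2ccccc2)c(OCc2ccccc2)c1 | starting material
2 | 4,5-bis(benzyloxy)-2-bromobenzaldehyde | O=Cc1cc(OCc2ccccc2)c(OCc2ccccc2)cc1Br | intermediate
3 | rac-1-[4,5-bis(benzyloxy)-2-bromophenyl]prop-2-en-1-ol | C=CC(O)c1cc(OCc2ccccc2)c(OCc2ccccc2)cc1Br | intermediate
4 | (S)-[4,5-bis(benzyloxy)-2-bromophenyl][(2R)-oxiran-2-yl]methanol | O[C@@H](c1cc(OCc2ccccc2)c(OCc2ccccc2)cc1Br)[C@H]1CO1 | intermediate
5 | 3,5-bis(benzyloxy)phenol | Oc1cc(OCc2ccccc2)cc(OCc2ccccc2)c1 | starting material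
6 | (2R)-2-{(R)-[4,5-bis(benzyloxy)-2-bromophenyl][3,5-bis(benzyloxy)phenoxy]methyl}oxirane | c1(OCc2ccccc2)cc(OCc2ccccc2)cc(c1)O[C@H](c1cc(OCc2ccccc2)c(OCc2ccccc2)cc1Br)[C@H]1CO1 | intermediate
7 | (+)-catechin, (2R,3S)-2-(3,4-dihydroxyphenyl)chromane-3,5,7-triol | Oc1cc(O)c2c(c1)O[C@H](c1ccc(O)c(O)c1)[C@@H](O)C2 | starting material
8 | (2R,3S)-5,7-bis(benzyloxy)-2-[3,4-bis(benzyloxy)phenyl]chroman-3-ol | c1c(OCc2ccccc2)cc(OCc2ccccc2)c2c1O[C@H](c1ccc(OCc3ccccc3)c(OCc3ccccc3)c1)[C@@H](O)C2 | intermediate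
9 | (2R,3S)-3,5,7-tris(benzyloxy)-2-[3,4-bis(benzyloxy)phenyl]chromane | c1c(OCc2ccccc2)cc(OCc2ccccc2)c2c1O[C@H](c1ccc(OCc3ccccc3)c(OCc3ccccc3)c1)[C@@H](OCc1ccccc1)C2 | intermediate
10 | (2R,3S)-3,5,7-tris(benzyloxy)-2-[3,4-bis(benzyloxy)phenyl]-8-bromochromane | Brc1c(OCc2ccccc2)cc(OCc2ccccc2)c2c1O[C@H](c1ccc(OCc3ccccc3)c(OCc3ccccc3)c1)[C@@H](OCc1ccccc1)C2 | intermediate
11 | 8-lithio derivative of 9 (aryllithium) | [Li]c1c(OCc2ccccc2)cc(OCc2ccccc2)c2c1O[C@H](c1ccc(OCc3ccccc3)c(OCc3ccccc3)c1)[C@@H](OCc1ccccc1)C2 | intermediate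
12 | lithium triisopropoxy[(2R,3S)-3,5,7-tris(benzyloxy)-2-(3,4-bis(benzyloxy)phenyl)chroman-8-yl]borate | [Li+].CC(C)O[B-](OC(C)C)(OC(C)C)c1c(OCc2ccccc2)cc(OCc2ccccc2)c2c1O[C@H](c1ccc(OCc3ccccc3)c(OCc3ccccc3)c1)[C@@H](OCc1ccccc1)C2 | intermediate
13 | (2R)-2-{(R)-[3,5-bis(benzyloxy)phenoxy][4,5-bis(benzyloxy)-2-((2R,3S)-3,5,7-tris(benzyloxy)-2-(3,4-bis(benzyloxy)phenyl)chroman-8-yl)phenyl]methyl}oxirane | c1(OCc2ccccc2)cc(OCc2ccccc2)cc(c1)O[C@H](c1cc(OCc2ccccc2)c(OCc2ccccc2)cc1-c1c(OCc2ccccc2)cc(OCc2ccccc2)c2c1O[C@H](c1ccc(OCc3ccccc3)c(OCc3ccccc3)c1)[C@@H](OCc1ccccc1)C2)[C@H]1CO1 | intermediate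
14 | (2R,3R)-5,7-bis(benzyloxy)-2-{4,5-bis(benzyloxy)-2-[(2R,3S)-3,5,7-tris(benzyloxy)-2-(3,4-bis(benzyloxy)phenyl)chroman-8-yl]phenyl}chroman-3-ol | C(Oc1cc(OCc2ccccc2)c2c(c1)O[C@H](c1cc(OCc3ccccc3)c(OCc3ccccc3)cc1-c1c(OCc3ccccc3)cc(OCc3ccccc3)c3c1O[C@H](c1ccc(OCc4ccccc4)c(OCc4ccccc4)c1)[C@@H](OCc1ccccc1)C3)[C@H](O)C2)c1ccccc1 | intermediate
15 | (2R,3R)-2-{2-[(2R,3S)-2-(3,4-dihydroxyphenyl)-3,5,7-trihydroxychroman-8-yl]-4,5-dihydroxyphenyl}chromane-3,5,7-triol | Oc1cc(O)c2c(c1)O[C@H](c1cc(O)c(O)cc1-c1c(O)cc(O)c3c1O[C@H](c1ccc(O)c(O)c1)[C@@H](O)C3)[C@H](O)C2 | target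

**Step count**
Total steps: 10. Longest linear sequence: 7 steps (steps 1, 2, 3, 4, 8, 9, 10).

**Steps most likely to fail**

Step 9. The gold may be sequestered by the many ether oxygens of the dimeric substrate. The activated epoxide may be intercepted intermolecularly by the very nucleophilic free C6 position of the lower ring A. The benzylic C2–O bond may ionize before the C–C bond forms, scrambling C2. Fallback: the order of ring closure and biaryl union is reversed. It sets out from 6, where no second flavan is present and the ortho bromine inductively retards ionization. Cyclization of 6 with AuCl3/AgOTf in ClCH2CH2Cl should give (2R,3R)-5,7-bis(benzyloxy)-2-[4,5-bis(benzyloxy)-2-bromophenyl]chroman-3-ol F1. Suzuki–Miyaura coupling of F1 with borate 12 (made from 10 as in step 8; Pd(OAc)2, SPhos, aq K3PO4, THF), which tolerates the free 3-hydroxyl, returns to the route at 14.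

Step 8. Oxidative addition next to the branched ether side chain may be slow, so that protodeboronation of the borate or hydrolytic opening of the epoxide overtakes cross-coupling. Fallback: the biaryl is formed at the aldehyde oxidation level, where the bromide is activated and unhindered and no epoxide is present. It sets out from 2 and 12. Their coupling (Pd(OAc)2, SPhos, aq K3PO4, THF) should give 4,5-bis(benzyloxy)-2-[(2R,3S)-3,5,7-tris(benzyloxy)-2-(3,4-bis(benzyloxy)phenyl)chroman-8-yl]benzaldehyde F2. Addition of CH2=CHMgBr gives 1-{4,5-bis(benzyloxy)-2-[(2R,3S)-3,5,7-tris(benzyloxy)-2-(3,4-bis(benzyloxy)phenyl)chroman-8-yl]phenyl}prop-2-en-1-ol F3 as both carbinol epimers. Sharpless kinetic-resolution epoxidation (Ti(OiPr)4, diisopropyl L-(+)-tartrate, t-BuOOH) converts the (R)-carbinol epimer into (S)-{4,5-bis(benzyloxy)-2-[(2R,3S)-3,5,7-tris(benzyloxy)-2-(3,4-bis(benzyloxy)phenyl)chroman-8-yl]phenyl}[(2R)-oxiran-2-yl]methanol F4. Mitsunobu etherification of F4 with 5 returns to the route at 13.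

Step 4. The alkoxyphosphonium ion may partly ionize at the electron-rich benzylic carbon, eroding the inversion, or the phenoxide may attack the epoxide. Fallback: the aryl ether is set by a base-mediated SN2 epoxide opening and the C3 configuration by an invertive epoxide closure. It sets out from 3 (the racemate or the (S)-enantiomer left over from step 3). A 1,3-hydroxyl transposition (O3ReOSiPh3 cat., Et2O, 0 °C) should give (E)-3-[4,5-bis(benzyloxy)-2-bromophenyl]prop-2-en-1-ol F5. Sharpless asymmetric epoxidation (Ti(OiPr)4, diisopropyl L-(+)-tartrate, t-BuOOH, 4 Å MS, CH2Cl2, −20 °C) gives [(2S,3S)-3-(4,5-bis(benzyloxy)-2-bromophenyl)oxiran-2-yl]methanol F6. Opening at the benzylic carbon by phenol 5 (NaOH, H2O/dioxane, 60 °C), with inversion, gives (2S,3R)-3-[4,5-bis(benzyloxy)-2-bromophenyl]-3-[3,5-bis(benzyloxy)phenoxy]propane-1,2-diol F7. Silylation of the primary hydroxyl (TBSCl, imidazole) gives (2S,3R)-3-[4,5-bis(benzyloxy)-2-bromophenyl]-3-[3,5-bis(benzyloxy)phenoxy]-1-[(tert-butyldimethylsilyl)oxy]propan-2-ol F8. Mesylation (MsCl, Et3N) gives (2S,3R)-3-[4,5-bis(benzyloxy)-2-bromophenyl]-3-[3,5-bis(benzyloxy)phenoxy]-1-[(tert-butyldimethylsilyl)oxy]propan-2-yl methanesulfonate F9. TBAF in THF removes the silyl group, and the primary alkoxide displaces the secondary mesylate with inversion, returning to the route at 6.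

**Further compounds**
F1 | step 9 | (2R,3R)-5,7-bis(benzyloxy)-2-[4,5-bis(benzyloxy)-2-bromophenyl]chroman-3-ol | C(Oc1cc(OCc2ccccc2)c2c(c1)O[C@H](c1cc(OCc3ccccc3)c(OCc3ccccc3)cc1Br)[C@H](O)C2)c1ccccc1
F2 | step 8 | 4,5-bis(benzyloxy)-2-[(2R,3S)-3,5,7-tris(benzyloxy)-2-(3,4-bis(benzyloxy)phenyl)chroman-8-yl]benzaldehyde | O=Cc1cc(OCc2ccccc2)c(OCc2ccccc2)cc1-c1c(OCc2ccccc2)cc(OCc2ccccc2)c2c1O[C@H](c1ccc(OCc3ccccc3)c(OCc3ccccc3)c1)[C@@H](OCc1ccccc1)C2
F3 | step 8 | 1-{4,5-bis(benzyloxy)-2-[(2R,3S)-3,5,7-tris(benzyloxy)-2-(3,4-bis(benzyloxy)phenyl)chroman-8-yl]phenyl}prop-2-en-1-ol, both carbinol epimers | C=CC(O)c1cc(OCc2ccccc2)c(OCc2ccccc2)cc1-c1c(OCc2ccccc2)cc(OCc2ccccc2)c2c1O[C@H](c1ccc(OCc3ccccc3)c(OCc3ccccc3)c1)[C@@H](OCc1ccccc1)C2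
F4 | step 8 | (S)-{4,5-bis(benzyloxy)-2-[(2R,3S)-3,5,7-tris(benzyloxy)-2-(3,4-bis(benzyloxy)phenyl)chroman-8-yl]phenyl}[(2R)-oxiran-2-yl]methanol | O[C@@H](c1cc(OCc2ccccc2)c(OCc2ccccc2)cc1-c1c(OCc2ccccc2)cc(OCc2ccccc2)c2c1O[C@H](c1ccc(OCc3ccccc3)c(OCc3ccccc3)c1)[C@@H](OCc1ccccc1)C2)[C@H]1CO1
F5 | step 4 | (E)-3-[4,5-bis(benzyloxy)-2-bromophenyl]prop-2-en-1-ol | OC/C=C/c1cc(OCc2ccccc2)c(OCc2ccccc2)cc1Br
F6 | step 4 | [(2S,3S)-3-(4,5-bis(benzyloxy)-2-bromophenyl)oxiran-2-yl]methanol | OC[C@@H]1O[C@H]1c3cc(OCc2ccccc2)c(OCc2ccccc2)cc3Br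
F7 | step 4 | (2S,3R)-3-[4,5-bis(benzyloxy)-2-bromophenyl]-3-[3,5-bis(benzyloxy)phenoxy]propane-1,2-diol | c1(OCc2ccccc2)cc(OCc2ccccc2)cc(c1)O[C@H](c1cc(OCc2ccccc2)c(OCc2ccccc2)cc1Br)[C@@H](O)CO
F8 | step 4 | (2S,3R)-3-[4,5-bis(benzyloxy)-2-bromophenyl]-3-[3,5-bis(benzyloxy)phenoxy]-1-[(tert-butyldimethylsilyl)oxy]propan-2-ol | c1(OCc2ccccc2)cc(OCc2ccccc2)cc(c1)O[C@H](c1cc(OCc2ccccc2)c(OCc2ccccc2)cc1Br)[C@@H](O)CO[Si](C)(C)C(C)(C)C
F9 | step 4 | (2S,3R)-3-[4,5-bis(benzyloxy)-2-bromophenyl]-3-[3,5-bis(benzyloxy)phenoxy]-1-[(tert-butyldimethylsilyl)oxy]propan-2-yl methanesulfonate | c1(OCc2ccccc2)cc(OCc2ccccc2)cc(c1)O[C@H](c1cc(OCc2ccccc2)c(OCc2ccccc2)cc1Br)[C@@H](OS(C)(=O)=O)CO[Si](C)(C)C(C)(C)C
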